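If partner is lost chiefly by pairing with itself, its time constant shortens as its charge grows. At one substrate charge and a steady dissolved substrate, the converted fraction then follows one clock: equivalents of partner times time. This product stands at 37.5 min in the new flask; call it the partner dose.

| setting | midnight | winter | flask |
|---|---|---|---|
| solid substrate | 0.010 M | 0.010 M | 0.010 M |
| partner | 0.75 equiv | 3 equiv | 1.50 equiv |
| remark | run made earlier | run made earlier |  |
| time |  |  | 25 min |

- midnight (time / min: target / %, solid product / %): 1.50: 0, 0; 4.00: 2, 0; 8.00: 7, 3; 20.0: 12, 8
- winter (time / min: target / %, solid product / %): 2.50: 6, 1; 8.00: 13, 10; 12.0: 17, 14; 20.0: 22, 14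

(standard deviation of a reading: 1.5 percentage points)

- for target the solid product is counted in
- as a solid, counted per litre of solution: solid substrate, solid product
- candidate steps: solid substrate <-> dissolved substrate; dissolved substrate + partner -> target; solid product <-> target; 2 partner -> homo dimer; partner -> decomposed reagent
- at the start none of the solid substrate is in solution
- dissolved substrate means what is dissolved; the solid is not counted in it

1. the target and solid product together standing at 25 min, as a percentage of the solid substrate charged
2. concentration of dissolved substrate in solution at 25 min, in percent of saturation

The target column already counts the solid product, so it reads the first question directly. Read it against dose. The midnight run at 8.00 min has dose 6.00 min and shows 7%. The winter run at 2.50 min has dose 7.50 min and shows 6%. With a scatter of 1.5 percentage points, these two agree, though the winter run carries 4.00 times the partner. The winter run then shows 17% at dose 36.0 min and 22% at dose 60.0 min. The new flask falls between these, and interpolation in the logarithm of dose gives 17.4%. One curve for both runs suggests one dissolved level in both, but not how high it stands, so this reckoning leaves the second question open.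

The forecast gave 31% (26% to 36%) and 85% (65% to 97%), holding that “the partner is largely spent”.

The flask gives 18.6% and 99.4%. At 1.38 min, partner goes to homo dimer 14 times as fast as to target.

    solid substrate ⇌ dissolved substrate, rate k1*(cs1 - [dissolved substrate]) while solid is left; crystals form when [dissolved substrate] > cs1 (solubility = 7.80 mM, k = 0.0115 s⁻¹)
    dissolved substrate + partner → target (k = 0.0424 L mol⁻¹ s⁻¹)
    solid product ⇌ target, rate k3*(cs3 - [target]) while solid is left; crystals form when [target] > cs3 (solubility = 0.440 mM, k = 0.0272 s⁻¹)
    2 partner → homo dimer (k = 0.124 L mol⁻¹ s⁻¹)
    partner → decomposed reagent (k = 6.95 × 10⁻⁵ s⁻¹)

The dose reckoning stands 1.2 points under the result, against a scatter of 1.5 points. The same flask read at 10 min has dose 15.0 min, equal to the midnight run at 20.0 min, so dose points to 12%. That flask computes to 11.2%.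

Readings and results were generated by integration from invented constants; the scatter is artificial.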